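By 30.0 min of the larch run the starting material has lost 40 percentage points of its charge, more than the 11.9% read as product, so 28 points of the charge stands in forms I do not read.

| flask | starting material | partner | free catalyst | second catalyst | temperature | remark | time |
|---|---|---|---|---|---|---|---|
| larch | 22 mM | 14 mM | 0.50 mM | 0.12 mM | 25 °C | run made earlier |  |
| amber | 20 mM | 4.00 mM | 0.50 mM | 0.25 mM | 25 °C |  | 2.5 h |
| green | 20 mM | 8.00 mM | 0.50 mM | 0.50 mM | 25 °C |  | 2.5 h |
| blue | 20 mM | 14.0 mM | 0.30 mM | 0.50 mM | 25 °C |  | 2.5 h |
| violet | 20 mM | 14.0 mM | 0.50 mM | 0.12 mM | 25 °C |  | 2.5 h |
| grey | 12 mM | 14.0 mM | 2.0 mM | 0.12 mM | 25 °C |  | 2.5 h |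

larch run (percent of the starting material charged)

| time / min | product / % | starting material / % |
|---|---|---|
| 2.00 | 0 | 86.0 |
| 6.00 | 1.3 | 73.3 |
| 10.0 | 3.6 | 67.9 |
| 15.0 | 5.6 | 65.0 |
| 25.0 | 9.7 | 61.2 |
| 30.0 | 11.9 | 59.9 |

(each reading ± 0.3 percentage points)

- no earlier run changes the charge of free catalyst; that part of a forecast is a guess
- no earlier run changes the charge of second catalyst; that part of a forecast is a guess

- the flasks by amount of product, in percent of the starting material charged, highest first, at 2.5 h (amber / green / blue / violet / grey)
- the same order at 10 h (amber / green / blue / violet / grey)
- the amount of product, in percent of the starting material charged of the flask you put first, at 2.5 h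
- the amount of product, in percent of the starting material charged of the flask you put last, at 2.5 h

Where does each flask stop? No reading shows the partner, so I assume, as my own reckoning, that each product takes up one partner. The larch run has then spent 0.187 of its partner by its last reading, so its readings leave this assumption untested. The quantity I carry is the partner ceiling, the partner charged over the starting material charged: 0.700 for blue and violet, where the partner is the limiting reagent, as it is for amber at 0.200 and green at 0.400. In grey the ratio is 1.17, so the starting material is limiting and the ceiling is the whole charge, 1.00.

Does each flask get there in time? The late product slope of the larch run reads 0.00420 min⁻¹, which, held constant as a rough measure, gives 0.630 of the charge over 2.5 h. Taken over from the larch run, that is more than the ceilings of amber and green, so I expect both close to their ceilings by then, with amber last. Violet's ceiling is higher than that reach, so I expect violet still climbing, above green. The catalyst charges are untested, so I leave blue, grey and violet unranked at 2.5 h. Over 10 h the same rough measure gives 2.52, a figure no flask can reach but more than any ceiling, so I expect grey first, blue and violet level, then green and amber.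

The forecast differs: it holds that “the partner acts catalytically”, and gives blue > green > grey > violet > amber at 2.5 h and blue > green > grey > violet > amber at 10 h, with 90% first and 36% last. Its figures for blue and amber stand above my ceilings for those two flasks.

The flasks give blue > grey > violet > green > amber at 2.5 h, from 66.5% in blue down to 18.2% in amber, and grey > blue > violet > green > amber at 10 h.

    starting material + free catalyst ⇌ free catalyst + open intermediate (K = 0.488, k = 180 L mol⁻¹ min⁻¹, Ea = 57.0 kJ mol⁻¹, ΔH = −82.0 kJ mol⁻¹)
    second catalyst + open intermediate ⇌ catalyst intermediate (K = 190 L mol⁻¹, k = 1120 L mol⁻¹ min⁻¹, Ea = 36.0 kJ mol⁻¹, ΔH = −28.0 kJ mol⁻¹)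
    partner + catalyst intermediate → second catalyst + product (k = 127 L mol⁻¹ min⁻¹, Ea = 46.0 kJ mol⁻¹)
    (constants at 25 °C)

At 10 h amber stands at 20.0%, green at 40.0% and blue at 70.0%, matching their ceilings of 0.200, 0.400 and 0.700. A neighbour of blue, charged with 34 mM of starting material, has its ceiling lowered to 0.412. At 2.5 h that flask gives 40.9% product, with 0.590% of its partner left, 19.1% as open intermediate and 39% of the starting material still unbound.

The earlier runs and the new flask come from a simulation for an exercise, and the scatter is random.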